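Cuts: first the two O–S bonds at O6 and O7, then O1–C8a of ring C, then C2–C3, and last C4–C4a. Rings A and B are bought intact.
Enabling feature: O1–C8a is an aryl–oxygen bond on ring A ortho to C4a, the carbon that carries the C4 carbonyl, so an enolate oxygen on a C4–C3–C2 chain can replace a halogen at C8a. A ring A with Br at C8a and oxygen at C5, C6 and C7 is mirror-symmetric 5-bromo-1,2,3-trimethoxybenzene plus one acyl group.
Forward: acetylation (C4–C4a), exchange of the three methyl ethers for MOM ethers, Claisen condensation with the ring-B ester (C2–C3), then copper-catalysed closure of ring C (O1–C8a).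
End game: acid frees the 5,6,7-triol while ring B stays benzylated, SO3 transfer goes to O6 and O7 (the 5-OH is chelated to C4=O), and neutral hydrogenolysis uncovers the 3',4'-catechol last.
Stereochemistry: the target has no stereocentre and no stereogenic double bond, so none has to be set.

Key step: step 5

Assumption: the sulfate esters are drawn in the hydrogen sulfate form, as in the target. They would be handled as sodium salts, and the acid form released only at the very end on a cold H+ resin.

Step 1
Reactants: 1 5-bromo-1,2,3-trimethoxybenzene; 2 acetyl chloride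
Product: 3 1-(6-bromo-2,3,4-trimethoxyphenyl)ethan-1-one
Conditions: AlCl3 (1.2 equiv), CH2Cl2, −10 → 0 °C; ice/aq. HCl
Reagents that add atoms: none
Why: Friedel–Crafts acylation: the two free ring positions of 1 are equivalent by symmetry and each lies para to one methoxy group and ortho to another, so the acylium ion can only enter next to bromine, which sets C4–C4a beside the future C8a, while low temperature and near-stoichiometric AlCl3 limit chelation-driven loss of the ortho methyl group.

Step 2
Reactants: 3 1-(6-bromo-2,3,4-trimethoxyphenyl)ethan-1-one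
Product: 4 1-(6-bromo-2,3,4-trihydroxyphenyl)ethan-1-one
Conditions: BBr3 (4.5 equiv), CH2Cl2, −78 °C → rt; ice-water
Reagents that add atoms: none
Why: Lewis-acid aryl methyl ether cleavage: BBr3 binds each methoxy oxygen and bromide removes the methyl group by SN2, a standard exhaustive demethylation that leaves the aryl bromide and the ketone untouched and also funnels any 2-O-demethylated ketone carried over from step 1 into the same triol.

Step 3
Reactants: 4 1-(6-bromo-2,3,4-trihydroxyphenyl)ethan-1-one
Product: 5 1-[6-bromo-2,3,4-tris(methoxymethoxy)phenyl]ethan-1-one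
Conditions: NaH (3.6 equiv), MOMCl (4 equiv), DMF, 0 °C → rt, Ar
Reagents that add atoms: chloromethyl methyl ether (MOMCl), COCCl
Why: Williamson-type O-alkylation (MOM ether formation): NaH converts all three phenols into phenoxides, the 2-hydroxyl included because the acetyl group is twisted out of plane by the ortho bromine and chelates it only weakly, and these displace chloride from the very reactive MOMCl to give acetals that withstand the basic steps 4 and 5 and leave under mild acid.

Step 4
Reactants: 5 1-[6-bromo-2,3,4-tris(methoxymethoxy)phenyl]ethan-1-one; 6 methyl 3,4-bis(benzyloxy)benzoate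
Product: 7 1-[6-bromo-2,3,4-tris(methoxymethoxy)phenyl]-3-[3,4-bis(benzyloxy)phenyl]propane-1,3-dione (largely enolised)
Conditions: NaH (2.5 equiv), THF, 65 °C; AcOH quench at 0 °C
Reagents that add atoms: none
Why: Crossed Claisen condensation: only ketone 5 can enolise, its carbonyl is shielded by two ortho substituents so self-aldol addition is suppressed, ester 6 has no α-hydrogen, and irreversible deprotonation of the 1,3-diketone drives the equilibrium forward.

Step 5
Reactants: 7 1-[6-bromo-2,3,4-tris(methoxymethoxy)phenyl]-3-[3,4-bis(benzyloxy)phenyl]propane-1,3-dione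
Product: 8 3',4'-bis(benzyloxy)-5,6,7-tris(methoxymethoxy)flavone
Conditions: CuI (10 mol %), 1,10-phenanthroline (20 mol %), K2CO3 (2 equiv), DMF, 100 °C, Ar
Reagents that add atoms: none
Why: Carbonate deprotonates the enolised diketone 7 and the chelating enolate hands its ring-B-side oxygen to monovalent copper; insertion of the metal into the neighbouring C8a–Br bond gives a seven-membered metallacycle of trivalent copper, and C–O reductive elimination from it delivers the 4H-chromen-4-one at once, without a separate dehydration or oxidation. The closest known reaction type is the intramolecular Ullmann O-arylation of 1-(2-haloaryl)-1,3-diketones, an established entry to flavones and chromones. Ring C closes as a six-membered ring made of O1, C2, C3, C4, C4a and C8a, the new bond joining an enolate oxygen to an aromatic sp2 carbon; arylation at C3 or at the oxygen on C4 would each demand a four-membered ring and is therefore excluded. No stereocentre is created. The selectivity that matters is C8a–Br against the methoxymethoxy group on the other ortho carbon (the future C5), which a purely base-driven addition–elimination could in principle expel: copper inserts only into the carbon–halogen bond, the three donor oxygens make ring A a poor partner for the uncatalysed pathway, and 100 °C is kept below the range where alkoxide displacement sets in. MOM and benzyl ethers do not react with carbonate or copper under these conditions.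

Step 6
Reactants: 8 3',4'-bis(benzyloxy)-5,6,7-tris(methoxymethoxy)flavone
Product: 9 3',4'-bis(benzyloxy)-5,6,7-trihydroxyflavone
Conditions: HCl (cat., 1.25 M in MeOH), MeOH–THF, 50 °C
Reagents that add atoms: none
Why: Acid-catalysed acetal exchange (MOM cleavage): protonation of the acetal and loss of the phenol give an oxocarbenium ion that methanol traps, under conditions that leave benzyl aryl ethers and the flavone core intact.

Step 7
Reactants: 9 3',4'-bis(benzyloxy)-5,6,7-trihydroxyflavone
Product: 10 3',4'-bis(benzyloxy)-5-hydroxyflavone-6,7-diyl bis(hydrogen sulfate)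
Conditions: Me3N·SO3 (8 equiv), Et3N, MeCN, 90 °C (sealed tube), Ar; Na+ exchange, C18 or Sephadex LH-20
Reagents that add atoms: sulfur trioxide–trimethylamine complex, C[N+](C)(C)S(=O)(=O)[O-]
Why: Phenol O-sulfation with an amine–SO3 complex: the free 6- and 7-phenoxides take up SO3 from the trimethylamine adduct, the 5-hydroxyl is held back by its hydrogen bond to the C4 carbonyl and by crowding between C4a and the new 6-sulfate, and ring B cannot react because it is still benzylated.

Step 8
Reactants: 10 3',4'-bis(benzyloxy)-5-hydroxyflavone-6,7-diyl bis(hydrogen sulfate)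
Product: 11 6-hydroxyluteolin 6,7-disulfate
Conditions: H2 (1 atm), Pd/C, MeOH–H2O, rt (on the disodium salt); cold Dowex 50W (H+ form), freeze-drying
Reagents that add atoms: none
Why: Catalytic hydrogenolysis of benzyl aryl ethers: at neutral pH the aryl sulfate monoester anions are inert, fully oxidised sulfur does not poison palladium, and the conjugated C2–C3 double bond of a flavone is not reduced at atmospheric pressure, so only the two O–CH2Ph bonds should break before a brief cold H+ exchange gives the acid form.

Compound list
1 | 5-bromo-1,2,3-trimethoxybenzene | COc1cc(Br)cc(OC)c1OC | starting material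
2 | acetyl chloride | CC(=O)Cl | starting material
3 | 1-(6-bromo-2,3,4-trimethoxyphenyl)ethan-1-one | CC(=O)c1c(Br)cc(OC)c(OC)c1OC | intermediate
4 | 1-(6-bromo-2,3,4-trihydroxyphenyl)ethan-1-one | CC(=O)c1c(Br)cc(O)c(O)c1O | intermediate
5 | 1-[6-bromo-2,3,4-tris(methoxymethoxy)phenyl]ethan-1-one | CC(=O)c1c(Br)cc(OCOC)c(OCOC)c1OCOC | intermediate
6 | methyl 3,4-bis(benzyloxy)benzoate | COC(=O)c1ccc(OCc2ccccc2)c(OCc2ccccc2)c1 | starting material
7 | 1-[6-bromo-2,3,4-tris(methoxymethoxy)phenyl]-3-[3,4-bis(benzyloxy)phenyl]propane-1,3-dione | COCOc1cc(Br)c(C(=O)CC(=O)c2ccc(OCc3ccccc3)c(OCc3ccccc3)c2)c(OCOC)c1OCOC | intermediate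
8 | 3',4'-bis(benzyloxy)-5,6,7-tris(methoxymethoxy)flavone | COCOc1cc2oc(-c3ccc(OCc4ccccc4)c(OCc4ccccc4)c3)cc(=O)c2c(OCOC)c1OCOC | intermediate
9 | 3',4'-bis(benzyloxy)-5,6,7-trihydroxyflavone | O=c1cc(-c2ccc(OCc3ccccc3)c(OCc3ccccc3)c2)oc2cc(O)c(O)c(O)c12 | intermediate
10 | 3',4'-bis(benzyloxy)-5-hydroxyflavone-6,7-diyl bis(hydrogen sulfate) | O=c1cc(-c2ccc(OCc3ccccc3)c(OCc3ccccc3)c2)oc2cc(OS(=O)(=O)O)c(OS(=O)(=O)O)c(O)c12 | intermediate
11 | 6-hydroxyluteolin 6,7-disulfate | O=c1cc(-c2ccc(O)c(O)c2)oc2cc(OS(=O)(=O)O)c(OS(=O)(=O)O)c(O)c12 | target

Total step count: 8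
Longest linear sequence: 8 steps (1 → 11); ester 6 enters as a purchased partner in step 4.

Steps most likely to fail

1. Step 7, the vicinal disulfation.
- **Risk:** The first sulfate anion, expected at O7, repels the reagent and crowds the flanked 6-hydroxyl, so the reaction may stall after one sulfation. Forcing it invites slow sulfation of the chelated 5-hydroxyl and a hard separation of polyanions.
- **Fallback:** This works with neutral, protected sulfate diesters instead of anions. Setting out from 9, 2,2,2-trichloroethyl chlorosulfate (ClS(=O)(=O)OCC(Cl)(Cl)Cl) with Et3N and DMAP in THF at 0 °C → rt should give 3',4'-bis(benzyloxy)-5-hydroxyflavone-6,7-diyl bis(2,2,2-trichloroethyl sulfate) F1, which is uncharged and can be purified on silica gel. Pd/C with HCO2NH4 in MeOH at rt should then remove both trichloroethyl groups by reductive fragmentation and both benzyl ethers by transfer hydrogenolysis in one operation. This rejoins the route at 11 and bypasses 10.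

2. Step 5, the ring C closure.
- **Risk:** Retro-Claisen cleavage of the diketone by carbonate and traces of water at 100 °C, protodebromination, or base-driven displacement of the ortho methoxymethoxy group may compete with the copper cycle.
- **Fallback:** This puts O1 on ring A first and closes O1–C2 instead.
  - Setting out from 5, Miyaura borylation (B2pin2, Pd(dppf)Cl2, KOAc, dioxane, 90 °C) should give 1-[2,3,4-tris(methoxymethoxy)-6-(4,4,5,5-tetramethyl-1,3,2-dioxaborolan-2-yl)phenyl]ethan-1-one F2.
  - Oxidation with NaBO3·4H2O in THF–H2O at rt should give 1-[6-hydroxy-2,3,4-tris(methoxymethoxy)phenyl]ethan-1-one F3.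
  - Claisen condensation of F3 with 6 (NaH, 4 equiv, THF, 65 °C) should give 1-[6-hydroxy-2,3,4-tris(methoxymethoxy)phenyl]-3-[3,4-bis(benzyloxy)phenyl]propane-1,3-dione F4.
  - Methanolic HCl at 50 °C should then dehydrate its cyclic hemiketal and strip the three MOM groups in the same pot, rejoining the route at 9.
  - The free hydroxyl is already engaged in the hemiketal when the acid arrives, and any 5,7,8-oxygenated isomer would drift to the 5,6,7-pattern by Wessely–Moser rearrangement.

3. Step 1, the acetylation.
- **Risk:** Acylation at the crowded carbon between bromine and methoxy may be slow. A longer exposure to AlCl3 brings chelation-assisted loss of methyl groups and migration or loss of bromine.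
- **Fallback:** This introduces the carbon as a smaller electrophile and adjusts the oxidation level afterwards.
  - Setting out from 1, Rieche formylation (Cl2CHOMe, TiCl4, CH2Cl2, 0 °C) should give 6-bromo-2,3,4-trimethoxybenzaldehyde F5.
  - Grignard addition of MeMgBr in THF at 0 °C should give racemic 1-(6-bromo-2,3,4-trimethoxyphenyl)ethan-1-ol F6.
  - Oxidation with DMP in CH2Cl2 at rt returns to the route at 3.

Further compounds
F1 | step 7 | 3',4'-bis(benzyloxy)-5-hydroxyflavone-6,7-diyl bis(2,2,2-trichloroethyl sulfate) | O=c1cc(-c2ccc(OCc3ccccc3)c(OCc3ccccc3)c2)oc2cc(OS(=O)(=O)OCC(Cl)(Cl)Cl)c(OS(=O)(=O)OCC(Cl)(Cl)Cl)c(O)c12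
F2 | step 5 | 1-[2,3,4-tris(methoxymethoxy)-6-(4,4,5,5-tetramethyl-1,3,2-dioxaborolan-2-yl)phenyl]ethan-1-one | CC(=O)c1c(B2OC(C)(C)C(C)(C)O2)cc(OCOC)c(OCOC)c1OCOC
F3 | step 5 | 1-[6-hydroxy-2,3,4-tris(methoxymethoxy)phenyl]ethan-1-one | CC(=O)c1c(O)cc(OCOC)c(OCOC)c1OCOC
F4 | step 5 | 1-[6-hydroxy-2,3,4-tris(methoxymethoxy)phenyl]-3-[3,4-bis(benzyloxy)phenyl]propane-1,3-dione | COCOc1cc(O)c(C(=O)CC(=O)c2ccc(OCc3ccccc3)c(OCc3ccccc3)c2)c(OCOC)c1OCOC
F5 | step 1 | 6-bromo-2,3,4-trimethoxybenzaldehyde | O=Cc1c(Br)cc(OC)c(OC)c1OC
F6 | step 1 | 1-(6-bromo-2,3,4-trimethoxyphenyl)ethan-1-ol (racemic) | CC(O)c1c(Br)cc(OC)c(OC)c1OC
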